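Readings and results are simulated for an exercise, noise included.

Begin with the easy step, the substrate: the north run holds 4.00 times the substrate of the north-west run, yet at 5.00 d they read 82% and 83% of the charge against a scatter of 1.5 percentage points. You may therefore read the rate as first order in substrate, and an error in that charge drops out of a factor taken at one conversion.

| setting | north-west | north | flask |
|---|---|---|---|
| substrate | 9.5 mM | 38 mM | 19 mM |
| coupling partner | 19 mM | 19 mM | 19.0 mM |
| free catalyst | 38 µM | 38 µM | 38 µM |
| second catalyst | 0.25 mM | 0.25 mM | 0.25 mM |
| added ligand | 90 µM | 90 µM | 90 µM |
| remark | run made earlier | run made earlier |  |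

| run | time / d | product / % | substrate / % |
|---|---|---|---|
| north-west | 0.417 | 3 | 98 |
| north-west | 0.833 | 2 | 96 |
| north-west | 1.25 | 5 | 96 |
| north-west | 2.50 | 5 | 89 |
| north-west | 5.00 | 17 | 83 |
| north | 1.04 | 2 | 97 |
| north | 2.08 | 5 | 90 |
| north | 3.00 | 10 | 89 |
| north | 4.00 | 15 | 84 |
| north | 5.00 | 16 | 82 |

(each reading ± 1.5 percentage points)

- factor on the rate of making product when 30% of the substrate are converted if free catalyst is charged twice over
- factor on the rate when 30% of the substrate are converted if free catalyst is charged at 200 µM instead

- "the catalyst" is free catalyst with its forms; second catalyst is a second catalyst
- no earlier run changes the charge of free catalyst; that part of a forecast is a guess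

Coupling partner and second catalyst stand at one charge in both runs, so the readings say nothing of them and I carry them as an open risk. The number you must know well is the added ligand, on a supposition of my own that these runs do not test: free catalyst sits one-to-one in an idle complex with added ligand, and the rate follows the part left unbound, which goes as catalyst charged over ligand left over.

In this flask that leaves 57.8% of the added ligand over, and this spare ligand, the fraction of the added ligand charge left once each catalyst has taken one, is what I carry. With the catalyst charge doubled it falls to 15.6%, so the first round gives 2 times 3.71, or 7.43. With added ligand 10% short, the same reckoning gives 17.2, more than 7.43, so this charge has to be known well. Going round once more, unbound catalyst hands ligand back, and with 15.6% less than 57.8% I expect this to lift the smaller spare by the larger share, so I commit to a factor below 7.43 but well above 2. At 200 µM the catalyst exceeds the added ligand, which becomes the limiting reagent of the binding and leaves 55.0% of the catalyst uncovered; that is a share rather than a factor, and I expect the factor to lie above plain proportion, 5.26.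

The forecast gives 1.9 (from 1.2 to 2.8) and 4 (from 1.8 to 7.5), noting that “ligation could cap the active catalyst at about 2.4-fold”.

The simulation gives 5.53 for the doubled charge, below my 7.43, and 18.4 at 200 µM. In this flask at 5.00 d, the idle complex holds 97.6% of the catalyst and free catalyst 2.35%, while 58.8% of the added ligand stays unbound, against the spare ligand of 57.8%.

    substrate + free catalyst → free catalyst + open intermediate (k = 1850 M⁻¹ h⁻¹)
    coupling partner + catalyst intermediate → second catalyst + product (k = 10500 M⁻¹ h⁻¹)
    second catalyst + open intermediate ⇌ catalyst intermediate (K = 15.0 M⁻¹, k = 352 M⁻¹ h⁻¹)
    free catalyst + added ligand ⇌ idle complex, settled at all times (K = 7.84 × 10⁵ M⁻¹)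

Carried to the flask charged at 200 µM, the same subtraction leaves 55.0% of the catalyst without ligand, and the share of free catalyst there at 30% conversion is 55.5%.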